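**Plan**
1. Labels: the decalin is numbered C1 (quaternary) to C8a as in naphthalene. Ring A is C4a, C5–C8, C8a; ring B is C1–C4, C4a, C8a. The bridge is C9 (CHMe), C10=C11, C12. Ring C is C13 (quaternary), C14=C15, C16, C17 and spiro C5'. Ring D is the tetronate O1'–C5'; ring E is the 11-membered carbocycle. The side chain C18–C20 sits on C16, C21 (CH2OH) on C15, and C22 is the ketone.
2. Enabling feature: ring B is a cyclohexene whose C3=C4 bond lies between C2 and C4a. C1 carries the acyl group C22, and the C5–C8 chain of ring A ties C4a to C8a. A retro-Diels–Alder cut of C4a–C8a and C1–C2 therefore opens rings A, B and E together to a 19-membered macrocyclic pentaene.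
3. Further cuts: C3–C4 (Suzuki–Miyaura ring closure), C3'–C22 (tetronate anion plus enal), C10=C11 (cross-metathesis), ring D (propiolate annulation of a ring C ketone), C13–allyl, and ring C (Michael/Claisen annulation of a dihydropyranone).
4. Forward order of rings: temporary dihydropyranone, ring C with a second temporary lactone, ring D, the 19-membered ring, then rings A, B and E at once in the last ring-forming step.
5. Stereochemistry: C19 comes from (R)-pent-4-en-2-ol and is relayed to C16, C13 and C5'. C9 comes from methyl (S)-3-hydroxy-2-methylpropanoate and C6 from (S)-citronellal. C1, C2, C4a and C8a come from the cycloaddition.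
6. Helpers: a bromine at C3 steers the diene face and is removed in step 22. The O-methyl group on ring D and two silyl ethers are removed in steps 23 and 24.

Key step: step 21

Assumption: read from the SMILES, the ring fusion is trans and the C6 methyl group is axial (cis to H4a); the route is built for exactly this configuration, hence (S)-citronellal.

**Step 1**
Reactants: 1 (R)-pent-4-en-2-ol; 2 acryloyl chloride
Product: 3 (R)-pent-4-en-2-yl acrylate
Conditions: Et3N, DMAP (cat.), CH2Cl2, 0 °C
Reagents that add atoms: none
Why: Esterification of a secondary alcohol with an acid chloride, which leaves the C19 stereocentre untouched.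

**Step 2**
Reactants: 3 (R)-pent-4-en-2-yl acrylate
Product: 4 (R)-6-methyl-5,6-dihydro-2H-pyran-2-one
Conditions: second-generation Grubbs catalyst RuCl2(=CHPh)(PCy3)(SIMes) (2 mol %), CH2Cl2 (0.01 M), reflux
Reagents that add atoms: none
Why: Ring-closing metathesis of the acrylate of a homoallylic alcohol is a standard entry to 5,6-dihydropyran-2-ones and does not touch C19.

**Step 3**
Reactants: 4 (R)-6-methyl-5,6-dihydro-2H-pyran-2-one; 5 methyl 3-oxopentanoate
Product: 8 bicyclic lactone trione (3R,4aR)-3,7-dimethylhexahydroisochromene-1,6,8-trione, via Michael adduct 6 (not isolated), via hydroxy ester 7 (not isolated)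
Conditions: DBU (0.1 equiv), THF, 0 °C to rt; LiN(iPr)2 (2.3 equiv), −78 to 0 °C; 1 M HCl; PPTS (cat.), PhMe, 80 °C
Reagents that add atoms: none
Why: The keto ester carbon (C15) adds in a Michael reaction axially to the half-chair lactone, anti to the C19 methyl group (4,6-trans lactone, sets C16, the acidic keto ester buffering the base), the keto ester dianion then acylates its terminal carbon C13 with the lactone carbonyl C5' (Claisen/Dieckmann-type closure of ring C, with retro-Michael blocked in the enolate), and the freed O19 lactonises onto the ester C21 to give a temporary ring that protects both.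

**Step 4**
Reactants: 8 bicyclic lactone trione
Product: 9 C13-allylated trione (allyl cis to the C18 methylene)
Conditions: allyl methyl carbonate (1.0 equiv), Pd(PPh3)4 (2 mol %), THF, rt
Reagents that add atoms: allyl methyl carbonate C=CCOC(=O)OC
Why: Tsuji–Trost allylation of a 2-methylcyclohexane-1,3-dione under neutral conditions gives C-allylation at C13, and axial attack on the sofa-shaped dionate whose flap C16 carries C18 equatorially leads straight to a chair and so places the allyl group cis to C18.

**Step 5**
Reactants: 9 C13-allylated trione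
Product: 10 C14 enol triflate
Conditions: Tf2O, iPr2NEt, CH2Cl2, −78 °C
Reagents that add atoms: triflic anhydride O=S(=O)(OS(=O)(=O)C(F)(F)F)C(F)(F)F
Why: The keto lactone is the only strongly enolised carbonyl pair left and C13 is quaternary, so O-triflation gives the C14=C15 enol triflate regiospecifically while the C5' ketone stays untouched.

**Step 6**
Reactants: 10 C14 enol triflate
Product: 11 unsaturated lactone ketone
Conditions: Pd(OAc)2 (5 mol %), PPh3 (10 mol %), HCO2H, Et3N, DMF, 60 °C
Reagents that add atoms: none
Why: Palladium-catalysed formate hydrogenolysis of an enol triflate replaces OTf by H and leaves C14=C15 in place, conjugated to the lactone.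

**Step 7**
Reactants: 11 unsaturated lactone ketone
Product: 12 triol (epimers at C5')
Conditions: iBu2AlH (6 equiv), CH2Cl2, −78 °C to rt; aq. potassium sodium tartrate
Reagents that add atoms: none
Why: 1,2-Reduction with iBu2AlH opens the temporary lactone to the allylic C21 alcohol and the C19 alcohol and also reduces the ketone, whose new carbinol configuration is irrelevant because it is reoxidised in step 9.

**Step 8**
Reactants: 12 triol
Product: 13 bis-silyl ether alcohol
Conditions: TBSCl (2.2 equiv), imidazole, DMF, 0 °C
Reagents that add atoms: tert-butyldimethylsilyl chloride CC(C)(C)[Si](C)(C)Cl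
Why: Silylation follows steric access, so the primary allylic and the unhindered secondary hydroxyl react while the carbinol next to quaternary C13 stays free.

**Step 9**
Reactants: 13 bis-silyl ether alcohol
Product: 14 ring C ketone
Conditions: Dess–Martin periodinane, pyridine, CH2Cl2, rt
Reagents that add atoms: none
Why: Dess–Martin oxidation of the remaining secondary alcohol under buffered conditions moves neither the double bond nor the silyl groups.

**Step 10**
Reactants: 14 ring C ketone
Product: 16 spiro methyl tetronate, via propargylic alcohol 15 (not isolated)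
Conditions: LiN(iPr)2, methyl propiolate, THF, −78 °C, then 14; MeOH, NaOMe (0.3 equiv), −78 to 40 °C; AcOH
Reagents that add atoms: methyl propiolate C#CC(=O)OC; methanol CO
Why: 1,2-Addition of lithium methyl propiolate, conjugate addition of methoxide and lactonisation is the standard annulation of a 4-methoxy-2(5H)-furanone onto a ketone, and the small acetylide attacks the half-chair axially on the face away from the C12 and C18 chains, which sets C5' with O1' cis to these chains.

**Step 11**
Reactants: 17 methyl (S)-3-hydroxy-2-methylpropanoate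
Product: 18 methyl (S)-3-(tert-butyldimethylsilyloxy)-2-methylpropanoate
Conditions: TBSCl, imidazole, CH2Cl2, rt
Reagents that add atoms: tert-butyldimethylsilyl chloride CC(C)(C)[Si](C)(C)Cl
Why: Standard silylation of a primary alcohol that leaves C9 untouched.

**Step 12**
Reactants: 18 methyl (S)-3-(tert-butyldimethylsilyloxy)-2-methylpropanoate
Product: 20 (R)-tert-butyl(dimethyl)(2-methylbut-3-enyloxy)silane, via aldehyde 19 (not isolated)
Conditions: iBu2AlH (1.05 equiv), PhMe, −78 °C; then Ph3PCH3Br/KOtBu (THF), −78 °C to rt
Reagents that add atoms: methyltriphenylphosphonium bromide C[P+](c1ccccc1)(c1ccccc1)c1ccccc1.[Br-]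
Why: Partial ester reduction at low temperature followed by Wittig methylenation without isolating the aldehyde avoids epimerisation of the alpha stereocentre C9.

**Step 13**
Reactants: 20 (R)-tert-butyl(dimethyl)(2-methylbut-3-enyloxy)silane
Product: 21 (R)-2-methylbut-3-en-1-ol
Conditions: HF·pyridine, THF, 0 °C
Reagents that add atoms: none
Why: Fluoride cleavage of the silyl ether frees the alcohol whose carbon later becomes C2.

**Step 14**
Reactants: 22 (S)-citronellal
Product: 23 2-[(1E,4S)-4,8-dimethylnona-1,7-dienyl]-4,4,5,5-tetramethyl-1,3,2-dioxaborolane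
Conditions: CH2(Bpin)2, lithium 2,2,6,6-tetramethylpiperidide, THF, 0 °C; then 22, −78 °C to rt
Reagents that add atoms: bis(pinacolboryl)methane CC1(C)OB(CB2OC(C)(C)C(C)(C)O2)OC1(C)C
Why: Boron-Wittig olefination of an aliphatic aldehyde gives the E-alkenyl boronate (C4=C4a) by syn elimination of boron and oxygen and leaves C6 and the trisubstituted alkene untouched.

**Step 15**
Reactants: 23 alkenyl boronate
Product: 25 (2E,6S,8E)-2,6-dimethyl-9-(pinacolboryl)nona-2,8-dienal, via allylic alcohol 24 (not isolated)
Conditions: SeO2 (0.2 equiv), tBuOOH, CH2Cl2, 0 °C to rt; filtered crude, MnO2, CH2Cl2, rt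
Reagents that add atoms: tert-butyl hydroperoxide CC(C)(C)OO
Why: Selenium dioxide allylic oxidation (ene reaction then [2,3]-shift) attacks the electron-rich trisubstituted alkene at its E-methyl group and MnO2 converges all material on the E-enal, the electron-poor alkenyl boronate being inert to both.

**Step 16**
Reactants: 16 spiro methyl tetronate; 21 (R)-2-methylbut-3-en-1-ol
Product: 26 chain-extended tetronate alcohol (C10=C11 E)
Conditions: second-generation Hoveyda–Grubbs catalyst RuCl2(=CH-C6H4-2-OiPr)(SIMes) (5 mol %), 21 (3 equiv), 1,4-benzoquinone (10 mol %), CH2Cl2, 40 °C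
Reagents that add atoms: none
Why: Olefin cross-metathesis between the unhindered allyl group and an allylically branched terminal alkene gives the E-alkene under thermodynamic control, and the trisubstituted and electron-poor double bonds do not take part.

**Step 17**
Reactants: 26 chain-extended tetronate alcohol; 25 boryl dienal
Product: 28 diol (epimers at C22), via dilithio species 27 (not isolated)
Conditions: LiN(iPr)2 (2.2 equiv), THF, −78 °C; 25; AcOH
Reagents that add atoms: none
Why: 4-Methoxy-2(5H)-furanones without hydrogen at C5' are lithiated at C3', and this vinyl anion adds 1,2 to the enal faster than to the pinacol boronate, the new carbinol centre being an inconsequential mixture.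

**Step 18**
Reactants: 28 diol
Product: 29 keto aldehyde
Conditions: Dess–Martin periodinane (3 equiv), pyridine, CH2Cl2, 0 °C
Reagents that add atoms: none
Why: Double Dess–Martin oxidation gives the C22 enone and the C2 aldehyde in one operation, the buffer and low temperature guarding the alpha-methyl beta,gamma-unsaturated aldehyde against epimerisation and conjugation.

**Step 19**
Reactants: 29 keto aldehyde
Product: 30 1,1-dibromoalkene
Conditions: CBr4, PPh3, CH2Cl2, 0 °C; then 29, 2,6-lutidine, −78 to 0 °C
Reagents that add atoms: carbon tetrabromide BrC(Br)(Br)Br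
Why: Ramirez dibromo-olefination (first stage of the Corey–Fuchs sequence) is neutral, fast at low temperature and selective for the aldehyde over the hindered ketone, and it supplies C3 together with the bromine helper.

**Step 20**
Reactants: 30 1,1-dibromoalkene
Product: 31 19-membered macrocyclic bromopentaene
Conditions: Pd(PPh3)4 (20 mol %), TlOEt (3 equiv), THF/H2O 4:1 (1 mM), rt
Reagents that add atoms: none
Why: In this intramolecular Suzuki–Miyaura coupling at high dilution, zerovalent palladium inserts selectively into the C–Br bond trans to C9, as is general for 1,1-dibromoalkenes, so C3–C4 forms with retention at both partners (Br cis to C9, C4=C4a E), and only now do diene and dienophile exist in one molecule.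

**Step 21**
Reactants: 31 19-membered macrocyclic bromopentaene
Product: 32 pentacyclic bromo adduct
Conditions: PhMe (0.5 mM), BHT (cat.), 100 °C
Reagents that add atoms: none
Why: On heating, the C8a=C1 enone (dienophile) and the C4a=C4–C3(Br)=C2 diene of 31 meet across the 19-membered ring in a concerted, suprafacial, asynchronous [4+2] cycloaddition, the closest known reaction type being the transannular Diels–Alder reaction of macrocyclic trienes, which is also known for 2-bromodienes. The C4a–C8a bond closes ring A as the six-membered tether ring (C5–C8 chain in a chair-like array), the C4a–C8a and C1–C2 bonds together close ring B as the cycloadduct ring, and the C1–C2 bond contracts the large ring to the 11-membered ring E. The E,E,E geometry fixes H8a cis to C22 and C5 cis to C9, and the endo position of C22, favoured by secondary overlap and by the short nine-atom bridge that must span C1 and C2 on one face, gives the trans ring fusion, so the relative configuration of C1, C2, C4a and C8a follows. The diene face is chosen by C9: A(1,3) strain with the bromine at C3 holds H9 in the diene plane, the C9 methyl group points away from the dienophile and C10 leads the bridge to the attacked face. This preference must outweigh the cost of the axial C6 methyl group in the chair-like tether (an A value of about 1.7 kcal/mol), which is why the bromine is there. No other diene or activated alkene is present, so chemoselectivity is not at issue.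

**Step 22**
Reactants: 32 pentacyclic bromo adduct
Product: 33 debrominated methyl tetronate
Conditions: Pd(PPh3)4 (10 mol %), Bu3SnH, PhMe, 70 °C
Reagents that add atoms: none
Why: Palladium-catalysed hydrogenolysis of the alkenyl bromide with a tin hydride replaces Br by H without moving C3=C4, and isolated alkenes, ketone and silyl ethers are inert.

**Step 23**
Reactants: 33 debrominated methyl tetronate
Product: 34 bis-silylated acyl tetronic acid
Conditions: LiCl, DMSO, 60 °C; 0.5 M HCl
Reagents that add atoms: none
Why: SN2 demethylation of the vinylogous carbonate by chloride in a dipolar aprotic solvent is the standard release of tetronic acids from their methyl ethers.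

**Step 24**
Reactants: 34 bis-silylated acyl tetronic acid
Product: 35 target CNP0189906.1
Conditions: HF·pyridine, pyridine, THF, 0 °C to rt
Reagents that add atoms: none
Why: Fluoride cleavage of both silyl ethers under mildly acidic conditions, tolerated by the acyl tetronic acid and the allylic alcohol, gives the target.

**Compound list**
1 | (R)-pent-4-en-2-ol | C[C@@H](O)CC=C | starting material
2 | acryloyl chloride | C=CC(=O)Cl | starting material
3 | (R)-pent-4-en-2-yl acrylate | C[C@H](CC=C)OC(=O)C=C | intermediate
4 | (R)-6-methyl-5,6-dihydro-2H-pyran-2-one | C[C@@H]1CC=CC(=O)O1 | intermediate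
5 | methyl 3-oxopentanoate | CCC(=O)CC(=O)OC | starting material
6 | methyl 2-[(2R,4R)-2-methyl-6-oxooxan-4-yl]-3-oxopentanoate (4,6-trans lactone; acidic CH as epimers) | CCC(=O)C(C(=O)OC)[C@@H]1C[C@@H](C)OC(=O)C1 | intermediate
7 | methyl (6R)-6-[(2R)-2-hydroxypropyl]-3-methyl-2,4-dioxocyclohexane-1-carboxylate (enolised, C1 and C3 labile) | CC1C(=O)C(C(=O)OC)[C@H](C[C@@H](C)O)CC1=O | intermediate
8 | (3R,4aR)-3,7-dimethylhexahydroisochromene-1,6,8-trione (enolised, C7 and C8a labile) | CC1C(=O)C2C(=O)O[C@H](C)C[C@@H]2CC1=O | intermediate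
9 | 7-allyl derivative of 8, C13 quaternary with allyl cis to C18 (C15-H labile) | C=CC[C@]1(C)C(=O)C2C(=O)O[C@H](C)C[C@@H]2CC1=O | intermediate
10 | C14 enol triflate of 9 | C=CC[C@]1(C)C(OS(=O)(=O)C(F)(F)F)=C2C(=O)O[C@H](C)C[C@@H]2CC1=O | intermediate
11 | unsaturated bicyclic lactone ketone (C14=C15; C13, C16, C19 as in the target) | C=CC[C@]1(C)C=C2C(=O)O[C@H](C)C[C@@H]2CC1=O | intermediate
12 | ring C triol: 2-allyl-4-(hydroxymethyl)-5-[(R)-2-hydroxypropyl]-2-methylcyclohex-3-en-1-ol (C13, C16, C19 as in the target; carbinol epimers) | C=CC[C@]1(C)C=C(CO)[C@H](C[C@@H](C)O)CC1O | intermediate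
13 | O19,O21-bis(tert-butyldimethylsilyl) ether of 12 | C=CC[C@]1(C)C=C(CO[Si](C)(C)C(C)(C)C)[C@H](C[C@@H](C)O[Si](C)(C)C(C)(C)C)CC1O | intermediate
14 | ring C ketone (2-allyl-2-methylcyclohex-3-enone; C13, C16, C19 as in the target) | C=CC[C@]1(C)C=C(CO[Si](C)(C)C(C)(C)C)[C@H](C[C@@H](C)O[Si](C)(C)C(C)(C)C)CC1=O | intermediate
15 | tertiary propargylic alcohol, methyl ynoate on C5' trans to the C12 and C18 chains | C=CC[C@]1(C)C=C(CO[Si](C)(C)C(C)(C)C)[C@H](C[C@@H](C)O[Si](C)(C)C(C)(C)C)C[C@@]1(O)C#CC(=O)OC | intermediate
16 | spiro 4-methoxy-2(5H)-furanone (rings C and D; C5', C13, C16, C19 as in the target; allyl on C13) | C=CC[C@]1(C)C=C(CO[Si](C)(C)C(C)(C)C)[C@H](C[C@@H](C)O[Si](C)(C)C(C)(C)C)C[C@]12OC(=O)C=C2OC | intermediate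
17 | methyl (S)-3-hydroxy-2-methylpropanoate | OC[C@H](C)C(=O)OC | starting material
18 | methyl (S)-3-(tert-butyldimethylsilyloxy)-2-methylpropanoate | CC(C)(C)[Si](C)(C)OC[C@H](C)C(=O)OC | intermediate
19 | (S)-3-(tert-butyldimethylsilyloxy)-2-methylpropanal | CC(C)(C)[Si](C)(C)OC[C@H](C)C=O | intermediate
20 | (R)-tert-butyl(dimethyl)(2-methylbut-3-enyloxy)silane | CC(C)(C)[Si](C)(C)OC[C@H](C)C=C | intermediate
21 | (R)-2-methylbut-3-en-1-ol | OC[C@H](C)C=C | intermediate
22 | (S)-citronellal | C[C@H](CC=O)CCC=C(C)C | starting material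
23 | 2-[(1E,4S)-4,8-dimethylnona-1,7-dienyl]-4,4,5,5-tetramethyl-1,3,2-dioxaborolane | C[C@H](C/C=C/B1OC(C)(C)C(C)(C)O1)CCC=C(C)C | intermediate
24 | (2E,6S,8E)-2,6-dimethyl-9-(pinacolboryl)nona-2,8-dien-1-ol | C[C@H](C/C=C/B1OC(C)(C)C(C)(C)O1)CC/C=C(\C)CO | intermediate
25 | (2E,6S,8E)-2,6-dimethyl-9-(pinacolboryl)nona-2,8-dienal | C[C@H](C/C=C/B1OC(C)(C)C(C)(C)O1)CC/C=C(\C)C=O | intermediate
26 | tetronate 16 extended to the (E)-C12–C11=C10–C9(Me)–CH2OH chain (C9 R) | OC[C@H](C)/C=C/C[C@]1(C)C=C(CO[Si](C)(C)C(C)(C)C)[C@H](C[C@@H](C)O[Si](C)(C)C(C)(C)C)C[C@]12OC(=O)C=C2OC | intermediate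
27 | O,C3'-dilithio derivative of 26 | [Li]OC[C@H](C)/C=C/C[C@]1(C)C=C(CO[Si](C)(C)C(C)(C)C)[C@H](C[C@@H](C)O[Si](C)(C)C(C)(C)C)C[C@]12OC(=O)C([Li])=C2OC | intermediate
28 | open-chain diol: C3'–CH(OH)–C1(Me)=C8a allylic carbinol (epimers) and primary C2 alcohol, E-alkenyl boronate at C4 | C[C@H](C/C=C/B1OC(C)(C)C(C)(C)O1)CC/C=C(\C)C(O)C1=C(OC)[C@]2(OC1=O)C[C@@H](C[C@@H](C)O[Si](C)(C)C(C)(C)C)C(CO[Si](C)(C)C(C)(C)C)=C[C@@]2(C)C/C=C/[C@@H](C)CO | intermediate
29 | keto aldehyde (C22 enone, C2 aldehyde) | C[C@H](C/C=C/B1OC(C)(C)C(C)(C)O1)CC/C=C(\C)C(=O)C1=C(OC)[C@]2(OC1=O)C[C@@H](C[C@@H](C)O[Si](C)(C)C(C)(C)C)C(CO[Si](C)(C)C(C)(C)C)=C[C@@]2(C)C/C=C/[C@@H](C)C=O | intermediate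
30 | open-chain 1,1-dibromoalkene (C2=C3Br2) with alkenyl boronate | C[C@H](C/C=C/B1OC(C)(C)C(C)(C)O1)CC/C=C(\C)C(=O)C1=C(OC)[C@]2(OC1=O)C[C@@H](C[C@@H](C)O[Si](C)(C)C(C)(C)C)C(CO[Si](C)(C)C(C)(C)C)=C[C@@]2(C)C/C=C/[C@@H](C)C=C(Br)Br | intermediate
31 | 19-membered macrocycle: E-enone C8a=C1, diene C2=C3(Br)–C4=C4a (Br cis to C9, C4=C4a E), E-C10=C11 | C[C@H]1CC/C=C(\C)C(=O)C2=C(OC)[C@]3(OC2=O)C[C@@H](C[C@@H](C)O[Si](C)(C)C(C)(C)C)C(CO[Si](C)(C)C(C)(C)C)=C[C@@]3(C)C/C=C/[C@@H](C)/C=C(Br)/C=C/C1 | intermediate
32 | pentacyclic adduct: full skeleton, all stereocentres as in the target, Br at C3, OMe at C4', two silyl ethers | C[C@H]1CC[C@@H]2[C@H](C=C(Br)[C@H]3[C@H](C)/C=C/C[C@]4(C)C=C(CO[Si](C)(C)C(C)(C)C)[C@H](C[C@@H](C)O[Si](C)(C)C(C)(C)C)C[C@]45OC(=O)C(=C5OC)C(=O)[C@@]23C)C1 | intermediate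
33 | debrominated adduct (OMe at C4', two silyl ethers) | C[C@H]1CC[C@@H]2[C@H](C=C[C@H]3[C@H](C)/C=C/C[C@]4(C)C=C(CO[Si](C)(C)C(C)(C)C)[C@H](C[C@@H](C)O[Si](C)(C)C(C)(C)C)C[C@]45OC(=O)C(=C5OC)C(=O)[C@@]23C)C1 | intermediate
34 | O19,O21-bis(tert-butyldimethylsilyl) ether of the target | C[C@H]1CC[C@@H]2[C@H](C=C[C@H]3[C@H](C)/C=C/C[C@]4(C)C=C(CO[Si](C)(C)C(C)(C)C)[C@H](C[C@@H](C)O[Si](C)(C)C(C)(C)C)C[C@]45OC(=O)C(=C5O)C(=O)[C@@]23C)C1 | intermediate
35 | CNP0189906.1 (C1 S, C2 S, C4a S, C6 S, C8a R, C9 R, C13 R, C16 R, C19 R, C5' S; C10=C11 E) | C[C@H]1CC[C@@H]2[C@H](C=C[C@H]3[C@H](C)/C=C/C[C@]4(C)C=C(CO)[C@H](C[C@@H](C)O)C[C@]45OC(=O)C(=C5O)C(=O)[C@@]23C)C1 | target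

**Step count**
Total step count: 24. Longest linear sequence: 19 (steps 1–10 and 16–24).

**Steps most likely to fail**

Step 21.
- What may go wrong: the cycloaddition may take the other diene face (the array with an equatorial C6 methyl group). It may pass through the exo array to a cis-decalin. It may also be too slow at temperatures that the doubly allylic C9–H tolerates.
- Fallback: the demethylation is moved ahead of the cycloaddition, so that the dienophile is activated and organised in a different way.
- Setting out from 31, LiCl in DMSO gives the free 3-acyl tetronic acid macrocycle F1. Its internal hydrogen bond holds C22=O coplanar with ring D and lowers the LUMO, as in the spontaneous decalin formation of polyenoyl tetramic and tetronic acids.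
- The transannular Diels–Alder reaction is then run at or below room temperature. If needed it is run on the chelate with Cu(OTf)2 and a C2-symmetric bis(oxazoline), which adds reagent control of the face. This gives the bromo adduct acid F2.
- Hydrogenolysis with Pd(PPh3)4 and Bu3SnH, as in step 22, returns to the route at 34.

Step 4.
- What may go wrong: facial selectivity at C13 may be poor or reversed, and O-allylation or a second allylation at C15 may intervene.
- Fallback: the order in which the two C13 substituents arrive is inverted, so that the same intrinsic facial preference now delivers the other group.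
- Setting out from 4, the Michael/Claisen/lactonisation sequence of step 3 is run with commercial methyl 3-oxohept-6-enoate in place of 5. This gives the 7-allyl trione F3.
- C-methylation of its dionate (MeI, K2CO3, acetone) then brings the methyl group in as the electrophile and returns to the route at 9.

Step 20.
- What may go wrong: oligomerisation, protodeboronation, or reaction of the second C–Br bond may compete with ring closure.
- Fallback: the diene is made by an intermolecular coupling and the large ring is closed at the isolated C10=C11 alkene instead.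
- Setting out from 21, Dess–Martin oxidation gives (R)-2-methylbut-3-enal F4, which is taken on at once with CBr4/PPh3 to (R)-1,1-dibromo-3-methylpenta-1,4-diene F5.
- Trans-selective Suzuki–Miyaura coupling of F5 with 25 (Pd(PPh3)4, TlOEt) gives the bromotetraenal F6.
- Tetronate 16 is deprotonated with LiN(iPr)2 and added to F6 to give the open-chain carbinol F7.
- Ring-closing metathesis with the second-generation Grubbs catalyst is run at this carbinol stage, where the dienophile is still unactivated. It gives the macrocyclic carbinol F8.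
- Dess–Martin oxidation returns to the route at 31.

**Further compounds**
F1 | step 21 | 19-membered macrocycle 31 with free C4' hydroxyl (3-acyl tetronic acid) | C[C@H]1CC/C=C(\C)C(=O)C2=C(O)[C@]3(OC2=O)C[C@@H](C[C@@H](C)O[Si](C)(C)C(C)(C)C)C(CO[Si](C)(C)C(C)(C)C)=C[C@@]3(C)C/C=C/[C@@H](C)/C=C(Br)/C=C/C1
F2 | step 21 | pentacyclic bromo adduct with free C4' hydroxyl | C[C@H]1CC[C@@H]2[C@H](C=C(Br)[C@H]3[C@H](C)/C=C/C[C@]4(C)C=C(CO[Si](C)(C)C(C)(C)C)[C@H](C[C@@H](C)O[Si](C)(C)C(C)(C)C)C[C@]45OC(=O)C(=C5O)C(=O)[C@@]23C)C1
F3 | step 4 | (3R,4aR)-7-allyl-3-methylhexahydroisochromene-1,6,8-trione | C=CCC1C(=O)C2C(=O)O[C@H](C)C[C@@H]2CC1=O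
F4 | step 20 | (R)-2-methylbut-3-enal | O=C[C@H](C)C=C
F5 | step 20 | (R)-1,1-dibromo-3-methylpenta-1,4-diene | BrC(Br)=C[C@H](C)C=C
F6 | step 20 | bromotetraenal (E-enal, C2=C3(Br)–C4=C4a diene, vinyl on C9) | C[C@H](C/C=C/C(Br)=C/[C@H](C)C=C)CC/C=C(\C)C=O
F7 | step 20 | open-chain C22 carbinol from 16 and F6 (epimers at C22) | C[C@H](C/C=C/C(Br)=C/[C@H](C)C=C)CC/C=C(\C)C(O)C1=C(OC)[C@]2(OC1=O)C[C@@H](C[C@@H](C)O[Si](C)(C)C(C)(C)C)C(CO[Si](C)(C)C(C)(C)C)=C[C@@]2(C)CC=C
F8 | step 20 | 19-membered macrocyclic C22 carbinol (epimers at C22) | C[C@H]1CC/C=C(\C)C(O)C2=C(OC)[C@]3(OC2=O)C[C@@H](C[C@@H](C)O[Si](C)(C)C(C)(C)C)C(CO[Si](C)(C)C(C)(C)C)=C[C@@]3(C)C/C=C/[C@@H](C)/C=C(Br)/C=C/C1
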